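## Retrosynthetic overview

- The target acid comes from its 2-(trimethylsilyl)ethyl ester by fluoride; the C15 acetate and the 13E alkene are carried from the first side-chain step.
- Key disconnection C9–C10: ring B is closed last, when a tertiary C10 radical (hydrogen-atom transfer to the ring-A alkene) adds 6-endo to C9 of a (Z)-α-alkylidene-β-acetoxy ester; loss of the C7 acetate leaves the Δ7-8-carboxylate, and C9 and C10 are set from C5.
- The radical acceptor comes from syn-hydroalumination of an ynoate (C8, C9, C11–C15, C17) and aldol addition to a ring-A aldehyde.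
- Ring A is made first: Robinson annulation, CBS reduction, then a Claisen shift that moves the carbinol chirality onto C5.
- The ynoate comes from γ-alkylation of the but-2-ynoic acid dianion with the 1,4-bromoacetate of isoprene.

Assumption: the SMILES is read as (5S,9R,10S)-15-acetoxylabda-7,13E-dien-17-oic acid (5α-H, 9α-H, 10β-CH3); labdane numbering is used for positions.

## Route

Step 1
Reactants: 1 isobutyraldehyde; 2 pent-1-en-3-one (ethyl vinyl ketone)
Product: 3 2,4,4-trimethylcyclohex-2-en-1-one
Conditions: H2SO4 (cat.), toluene, 50 °C, then reflux (Dean–Stark)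
Reagents that add atoms: none
Why: Acid-catalysed Robinson annulation (Michael addition of the aldehyde enol, then aldol condensation through the ethyl CH2) builds ring A with the gem-dimethyl carbon and the future C10 methyl; no stereocentre.

Step 2
Reactants: 3 2,4,4-trimethylcyclohex-2-en-1-one
Product: 4 (R)-2,4,4-trimethylcyclohex-2-en-1-ol
Conditions: (S)-1-methyl-3,3-diphenyltetrahydro-1H,3H-pyrrolo[1,2-c][1,3,2]oxazaborole (10 mol %), BH3·SMe2, THF, −20 °C, slow addition of 3; aq. work-up
Reagents that add atoms: none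
Why: CBS reduction; the α-methyl-substituted alkene arm is the large group, so the (S)-catalyst gives the (R)-allylic alcohol (≥95% ee expected), the only external source of chirality in the route.

Step 3
Reactants: 4 (R)-2,4,4-trimethylcyclohex-2-en-1-ol; 5 butyl vinyl ether
Product: 7 (S)-2-(2,6,6-trimethylcyclohex-2-en-1-yl)acetaldehyde, via allyl vinyl ether 6 (not isolated)
Conditions: Pd(OCOCF3)2 (1 mol %), 4,7-diphenyl-1,10-phenanthroline, Et3N (cat.), neat 5, 75 °C; then volatiles off, xylene, 190 °C (sealed tube)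
Reagents that add atoms: none
Why: Catalytic vinyl transfer then thermal Claisen [3,3] rearrangement, suprafacial across the ring, so the C5–C6 bond forms on the face the C–O bond leaves: (R)-carbinol gives (S)-C5, and the alkene lands at C1=C10 where the radical is needed.

Step 4
Reactants: 8 isoprene
Product: 9 (E)-4-bromo-3-methylbut-2-en-1-yl acetate
Conditions: N-bromosuccinimide, AcOH, 15–20 °C; fractional distillation
Reagents that add atoms: N-bromosuccinimide (O=C1CCC(=O)N1Br); acetic acid (CC(=O)O)
Why: Electrophilic 1,4-bromoacetoxylation of the diene: Br+ adds to the more substituted alkene and acetate attacks the far allylic terminus, giving mainly the E isomer (minor 1,2-adduct and Z isomer are removed by distillation).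

Step 5
Reactants: 10 but-2-ynoic acid; 9 (E)-4-bromo-3-methylbut-2-en-1-yl acetate
Product: 12 (6E)-8-acetoxy-6-methyloct-6-en-2-ynoic acid, via dilithio dianion 11 (not isolated)
Conditions: LiN(i-Pr)2 (2.0 equiv), THF/HMPA, −78 °C; then 9, −78 → −40 °C; dil. HCl
Reagents that add atoms: none
Why: γ-Alkylation of the 2-butynoic acid dianion (the cumulenolate reacts at its terminal carbon with the soft primary allylic bromide by SN2); the alkene geometry is untouched and the acetate survives because bromide displacement at −78 °C is much faster than ester attack.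

Step 6
Reactants: 12 (6E)-8-acetoxy-6-methyloct-6-en-2-ynoic acid
Product: 13 2-(trimethylsilyl)ethyl (6E)-8-acetoxy-6-methyloct-6-en-2-ynoate
Conditions: 2-(trimethylsilyl)ethanol, N,N'-dicyclohexylcarbodiimide, 4-(dimethylamino)pyridine (cat.), CH2Cl2, 0 °C
Reagents that add atoms: 2-(trimethylsilyl)ethanol (C[Si](C)(C)CCO)
Why: Steglich esterification; this ester is later cleaved by fluoride at silicon, so its removal does not depend on the hindered C8 carbonyl and leaves the acetate alone.

Step 7
Reactants: 13 2-(trimethylsilyl)ethyl (6E)-8-acetoxy-6-methyloct-6-en-2-ynoate; 7 (S)-2-(2,6,6-trimethylcyclohex-2-en-1-yl)acetaldehyde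
Product: 16 2-(trimethylsilyl)ethyl (2Z,6E)-8-acetoxy-2-{1-acetoxy-2-[(1S)-2,6,6-trimethylcyclohex-2-en-1-yl]ethyl}-6-methylocta-2,6-dienoate (both C7 epimers), via vinylalane 14 (not isolated), via aluminium aldolate 15 (not isolated)
Conditions: i-Bu2AlH (1.05 equiv), HMPA, THF, 0 °C; then 7, 0 °C → rt; then Ac2O, pyridine, 4-(dimethylamino)pyridine (cat.), 0 °C
Reagents that add atoms: acetic anhydride (CC(=O)OC(C)=O)
Why: Conjugate syn-hydroalumination of the ynoate by the i-Bu2AlH–HMPA complex puts Al on C8 and H on C9 cis, so aldol addition to 7 with retention leaves the C11 chain cis to the ester (Z), and the aluminium alkoxide is acetylated in the flask; C7 forms as both epimers, which is harmless because this centre is destroyed in step 8.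

Step 8
Reactants: 16 2-(trimethylsilyl)ethyl (2Z,6E)-8-acetoxy-2-{1-acetoxy-2-[(1S)-2,6,6-trimethylcyclohex-2-en-1-yl]ethyl}-6-methylocta-2,6-dienoate
Product: 17 2-(trimethylsilyl)ethyl (1R,4aS,8aS)-1-[(3E)-5-acetoxy-3-methylpent-3-en-1-yl]-5,5,8a-trimethyl-1,4,4a,5,6,7,8,8a-octahydronaphthalene-2-carboxylate
Conditions: Fe(acac)3 (0.5 equiv), PhSiH3 (2.5 equiv, syringe pump), EtOH/ethylene glycol 5:1, 0.01 M, 60 °C, Ar
Reagents that add atoms: none
Why: Proposed new method: the iron hydride made from Fe(acac)3 and PhSiH3 gives H• to C1 of the only electron-rich, undeactivated alkene (the C13 alkene is inductively deactivated by its allylic acetate, the acrylate is electron-poor); the tertiary C10 radical closes 6-endo on C9 through a chair in which the equatorial C5 tether attacks anti to the axial C4 methyl (trans fusion, 10β-CH3) and the Z-acrylate holds C11 equatorial (9α-H); the C8 α-ester radical is reduced by divalent iron to the enolate, which expels the C7 acetate (E1cB) to give the Δ7 ester; the closest known reaction types are hydrogen-atom-transfer-initiated Giese cyclisations to trans-decalins and radical additions to Morita–Baylis–Hillman acetates with loss of acetate.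

Step 9
Reactants: 17 2-(trimethylsilyl)ethyl (1R,4aS,8aS)-1-[(3E)-5-acetoxy-3-methylpent-3-en-1-yl]-5,5,8a-trimethyl-1,4,4a,5,6,7,8,8a-octahydronaphthalene-2-carboxylate
Product: 18 (1R,4aS,8aS)-1-[(3E)-5-acetoxy-3-methylpent-3-en-1-yl]-5,5,8a-trimethyl-1,4,4a,5,6,7,8,8a-octahydronaphthalene-2-carboxylic acid (the target)
Conditions: Bu4NF (2 equiv), THF, 0 °C → rt; aq. NH4Cl/dil. HCl
Reagents that add atoms: none
Why: Fluoride attacks silicon and the ester fragments to carboxylate, ethene and Me3SiF (β-elimination); the primary acetate, both alkenes and all stereocentres are untouched.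

## Compound list

1 | isobutyraldehyde | CC(C)C=O | starting material
2 | pent-1-en-3-one | CCC(=O)C=C | starting material
3 | 2,4,4-trimethylcyclohex-2-en-1-one | CC1=CC(C)(C)CCC1=O | intermediate
4 | (R)-2,4,4-trimethylcyclohex-2-en-1-ol | CC1=CC(C)(C)CC[C@H]1O | intermediate
5 | butyl vinyl ether | C=COCCCC | starting material
6 | (R)-2,4,4-trimethylcyclohex-2-en-1-yl vinyl ether | CC1=CC(C)(C)CC[C@H]1OC=C | intermediate
7 | (S)-2-(2,6,6-trimethylcyclohex-2-en-1-yl)acetaldehyde | O=CC[C@@H]1C(C)=CCCC1(C)C | intermediate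
8 | isoprene | C=CC(C)=C | starting material
9 | (E)-4-bromo-3-methylbut-2-en-1-yl acetate | CC(=O)OC/C=C(\C)CBr | intermediate
10 | but-2-ynoic acid | CC#CC(=O)O | starting material
11 | dilithio dianion of but-2-ynoic acid (C4-lithiated lithium but-2-ynoate) | [Li+].[Li+].[CH2-]C#CC(=O)[O-] | intermediate
12 | (6E)-8-acetoxy-6-methyloct-6-en-2-ynoic acid | OC(=O)C#CCC/C(C)=C/COC(C)=O | intermediate
13 | 2-(trimethylsilyl)ethyl (6E)-8-acetoxy-6-methyloct-6-en-2-ynoate | C[Si](C)(C)CCOC(=O)C#CCC/C(C)=C/COC(C)=O | intermediate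
14 | 2-(trimethylsilyl)ethyl (2E,6E)-8-acetoxy-2-(diisobutylalumanyl)-6-methylocta-2,6-dienoate (Al and H cis) | CC(C)C[Al](CC(C)C)/C(C(=O)OCC[Si](C)(C)C)=C/CC/C(C)=C/COC(C)=O | intermediate
15 | diisobutylaluminium alkoxide of the (2Z,6E) aldol adduct of 14 and 7 (both C7 epimers) | CC(C)C[Al](CC(C)C)OC(C[C@@H]1C(C)=CCCC1(C)C)/C(C(=O)OCC[Si](C)(C)C)=C/CC/C(C)=C/COC(C)=O | intermediate
16 | 2-(trimethylsilyl)ethyl (2Z,6E)-8-acetoxy-2-{1-acetoxy-2-[(1S)-2,6,6-trimethylcyclohex-2-en-1-yl]ethyl}-6-methylocta-2,6-dienoate (both C7 epimers) | CC(=O)OC(C[C@@H]1C(C)=CCCC1(C)C)/C(C(=O)OCC[Si](C)(C)C)=C/CC/C(C)=C/COC(C)=O | intermediate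
17 | 2-(trimethylsilyl)ethyl (5S,9R,10S)-15-acetoxylabda-7,13E-dien-17-oate | CC(=O)OC/C=C(\C)CC[C@H]1C(C(=O)OCC[Si](C)(C)C)=CC[C@H]2C(C)(C)CCC[C@]12C | intermediate
18 | (5S,9R,10S)-15-acetoxylabda-7,13E-dien-17-oic acid | CC(=O)OC/C=C(\C)CC[C@H]1C(C(=O)O)=CC[C@H]2C(C)(C)CCC[C@]12C | target

## Step count and risks

Total: 9 steps. Longest linear sequence: 6 steps (1–3, then 7–9; the side-chain branch 4–6, then 7–9, is equally long).

**Step 8 (highest risk).** Hydrogen-atom transfer may go to the C13 alkene or the acrylate instead of the ring alkene, or the C10 radical may be reduced before it cyclises. The fallback sets out from 7 and comes back at 17, and it removes the competing alkene from the cyclisation substrate. Hexa-1,5-diyne (six non-hydrogen atoms) is mono-lithiated (n-BuLi, THF, −78 °C) and carboxylated with CO2 to hepta-2,6-diynoic acid F1. This is esterified as in step 6 to 2-(trimethylsilyl)ethyl hepta-2,6-diynoate F2 and coupled with 7 under the step 7 conditions to the truncated (Z)-allylic acetate F3. The Fe(acac)3/PhSiH3 cyclisation, now with a single electron-rich alkene, gives the C9-butynyl bicyclic ester F4. Negishi carboalumination (Me3Al, Cp2ZrCl2 cat., CH2Cl2; then paraformaldehyde, THF) builds the (E)-allylic alcohol F5, and Ac2O/pyridine gives 17.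

**Step 7.** i-Bu2AlH may attack the C15 acetate, and allenolate equilibration may erode the Z geometry that fixes C9. The fallback sets out from 13 and comes back at 16, and it uses a hydride-free vinyl-metal addition. Pd(PPh3)4-catalysed syn-hydrostannation (Bu3SnH, THF, 0 °C) gives the α-stannyl enoate F6. I2 (CH2Cl2, 0 °C) gives the α-iodo enoate F7 with retention. Nozaki–Hiyama–Kishi addition to 7 (CrCl2, NiCl2 cat., DMF, rt) gives the hydroxy ester F8 with the alkene geometry kept, and Ac2O/pyridine gives 16.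

**Step 3.** Vinyl transfer to a hindered secondary alcohol may stall, and the [3,3] shift forms a bond next to a quaternary carbon. The fallback sets out from 4 and comes back at 7, and it goes through the ester oxidation level. A Johnson orthoester Claisen rearrangement (trimethyl orthoacetate, cat. EtCO2H, 140 °C, MeOH distilled off) gives the methyl ester F9 with the same suprafacial chirality transfer, and i-Bu2AlH (toluene, −78 °C) gives 7.

## Further compounds

F1 | step 8 | hepta-2,6-diynoic acid | C#CCCC#CC(=O)O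
F2 | step 8 | 2-(trimethylsilyl)ethyl hepta-2,6-diynoate | C#CCCC#CC(=O)OCC[Si](C)(C)C
F3 | step 8 | 2-(trimethylsilyl)ethyl (2Z)-2-{1-acetoxy-2-[(1S)-2,6,6-trimethylcyclohex-2-en-1-yl]ethyl}hept-2-en-6-ynoate (both C7 epimers) | CC(=O)OC(C[C@@H]1C(C)=CCCC1(C)C)/C(C(=O)OCC[Si](C)(C)C)=C/CCC#C
F4 | step 8 | 2-(trimethylsilyl)ethyl (1R,4aS,8aS)-1-(but-3-yn-1-yl)-5,5,8a-trimethyl-1,4,4a,5,6,7,8,8a-octahydronaphthalene-2-carboxylate | C#CCC[C@H]1C(C(=O)OCC[Si](C)(C)C)=CC[C@H]2C(C)(C)CCC[C@]12C
F5 | step 8 | 2-(trimethylsilyl)ethyl (1R,4aS,8aS)-1-[(3E)-5-hydroxy-3-methylpent-3-en-1-yl]-5,5,8a-trimethyl-1,4,4a,5,6,7,8,8a-octahydronaphthalene-2-carboxylate | OC/C=C(\C)CC[C@H]1C(C(=O)OCC[Si](C)(C)C)=CC[C@H]2C(C)(C)CCC[C@]12C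
F6 | step 7 | 2-(trimethylsilyl)ethyl (2E,6E)-8-acetoxy-6-methyl-2-(tributylstannyl)octa-2,6-dienoate | CCCC[Sn](CCCC)(CCCC)/C(C(=O)OCC[Si](C)(C)C)=C/CC/C(C)=C/COC(C)=O
F7 | step 7 | 2-(trimethylsilyl)ethyl (2E,6E)-8-acetoxy-2-iodo-6-methylocta-2,6-dienoate | I/C(C(=O)OCC[Si](C)(C)C)=C/CC/C(C)=C/COC(C)=O
F8 | step 7 | 2-(trimethylsilyl)ethyl (2Z,6E)-8-acetoxy-2-{1-hydroxy-2-[(1S)-2,6,6-trimethylcyclohex-2-en-1-yl]ethyl}-6-methylocta-2,6-dienoate (both C7 epimers) | OC(C[C@@H]1C(C)=CCCC1(C)C)/C(C(=O)OCC[Si](C)(C)C)=C/CC/C(C)=C/COC(C)=O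
F9 | step 3 | methyl (S)-2-(2,6,6-trimethylcyclohex-2-en-1-yl)acetate | COC(=O)C[C@@H]1C(C)=CCCC1(C)C
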